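**Retrosynthetic overview**
- The strategy rests on the trisubstituted C9'(CH3)=C10'H alkene of the chain. It lies between the C7'≡C8' alkyne on ring B and C11'=C12'. Methyl C19' is cis to C11' and alkyne carbon C8' is trans to it.
- Key cut: C9'–C19' and C10'–C11' are made in one pot from a ring B buta-1,3-diyne, trimethylaluminium and an all-E C26 heptaenyl iodide that carries ring A.
- The C26 iodide comes from iodo-olefination of a C25 aldehyde. That aldehyde comes from a Wittig reaction (C11=C12) of a ring A C15 phosphonium salt with the C10 dialdehyde.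
- C6 of ring A is set by acetylide addition to the (R)-4-hydroxy enone, which should give the 3,6-trans diol. C3 is then inverted to reach the 3,6-cis diol. The ring B diyne comes from the enol triflate of silylated (4R,6R)-actinol and a butadiynylzinc.
- No ring is formed. Rings A and B both come intact from ketoisophorone.

Key step: step 18

Remark: the SMILES reads as (3S,6R,3'R), with the two hydroxyls of ring A cis. Carotenoid numbering is used for positions. Ring A is C1–C6 (dihydroxy ring) and ring B is C1'–C6' (acetylenic ring).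

**Ring B half**

Step 1
Reactants: 1 ketoisophorone (2,6,6-trimethylcyclohex-2-ene-1,4-dione)
Product: 2 (6R)-2,2,6-trimethylcyclohexane-1,4-dione (levodione)
Conditions: OYE2 ene-reductase, NADP+ (cat.), glucose dehydrogenase, D-glucose, phosphate buffer pH 7, 30 °C
Reagents that add atoms: none
Why: Biocatalytic asymmetric C=C reduction by a flavin ene-reductase (Old Yellow Enzyme type) adds hydride and proton anti across the activated C2=C3 bond, and the binding mode in the active site fixes the methyl-bearing carbon as (6R).

Step 2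
Reactants: 2 (6R)-2,2,6-trimethylcyclohexane-1,4-dione
Product: 3 (4R,6R)-4-hydroxy-2,2,6-trimethylcyclohexan-1-one (actinol)
Conditions: H2, Raney Ni, MeOH, 20 °C; crystallisation
Reagents that add atoms: none
Why: Chemoselective heterogeneous hydrogenation of the unhindered C4 carbonyl (C1 is flanked by a quaternary and a tertiary carbon); the axial C2 methyl blocks the axial face, so hydrogen arrives equatorially and leaves the axial (4R) hydroxyl trans to the C6 methyl, the minor cis alcohol being removed by crystallisation.

Step 3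
Reactants: 3 (4R,6R)-actinol
Product: 4 (4R,6R)-4-(tert-butyldimethylsilyloxy)-2,2,6-trimethylcyclohexan-1-one
Conditions: TBSCl, imidazole, DMF, 23 °C
Reagents that add atoms: tert-butyldimethylsilyl chloride CC(C)(C)[Si](C)(C)Cl
Why: Imidazole-promoted silylation of the only hydroxyl, with no stereocentre touched.

Step 4
Reactants: 4 silylated actinol
Product: 6 (R)-4-(tert-butyldimethylsilyloxy)-2,6,6-trimethylcyclohex-1-en-1-yl trifluoromethanesulfonate, via lithium enolate 5 (not isolated)
Conditions: lithium diisopropylamide, THF, −78 °C; PhNTf2, −78→23 °C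
Reagents that add atoms: N-phenylbis(trifluoromethanesulfonimide) O=S(=O)(N(c1ccccc1)S(=O)(=O)C(F)(F)F)C(F)(F)F
Why: Only C6 can be deprotonated, so enolate O-triflation gives a single tetrasubstituted enol triflate; the C6 stereocentre is erased and C4 (later C3') is untouched.

Step 5
Reactants: 6 ring B enol triflate; 7 1,4-bis(trimethylsilyl)buta-1,3-diyne
Product: 10 (R)-tert-butyldimethyl{[3,5,5-trimethyl-4-(4-trimethylsilylbuta-1,3-diyn-1-yl)cyclohex-3-en-1-yl]oxy}silane, via lithium diynide 8 (not isolated), via diynylzinc bromide 9 (not isolated)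
Conditions: 7, MeLi·LiBr, THF, 0→23 °C; ZnBr2, 0 °C; 6, Pd(PPh3)4 (5 mol%), 23→50 °C
Reagents that add atoms: none
Why: Methyllithium cleaves one C–Si bond of 7, zinc bromide turns the lithium diynide into the softer diynylzinc, and Negishi alkynylation (oxidative addition of zerovalent palladium into the hindered C6'–OTf bond, transmetalation, reductive elimination) forms C6'–C7' without the copper-mediated diyne homocoupling that a Sonogashira protocol risks.

Step 6
Reactants: 10 silyl-capped ring B diyne
Product: 11 (R)-tert-butyl{[4-(buta-1,3-diyn-1-yl)-3,5,5-trimethylcyclohex-3-en-1-yl]oxy}dimethylsilane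
Conditions: K2CO3 (cat.), MeOH/THF, 0 °C
Reagents that add atoms: none
Why: Methoxide-induced protiodesilylation removes only the alkynyl trimethylsilyl group, the secondary silyl ether being inert to catalytic K2CO3 in methanol; the terminal diyne is kept cold in solution, dried and used at once.

**Ring A half**

Step 7
Reactants: 1 ketoisophorone
Product: 12 (R)-4-hydroxy-2,6,6-trimethylcyclohex-2-en-1-one
Conditions: RuCl[(R,R)-TsDPEN](p-cymene) (1 mol%), KOtBu (cat.), iPrOH, 23 °C; crystallisation
Reagents that add atoms: none
Why: Noyori-type asymmetric transfer hydrogenation reduces only the C4 carbonyl because C1 is screened by the gem-dimethyl carbon and the C2 methyl; the alkenyl flank takes the place of the aryl group of an aryl ketone in the six-membered hydride/proton transfer state, so the (R,R)-ligand should give the (R)-carbinol (later C3), whose enantiopurity can be raised by crystallisation.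

Step 8
Reactants: 13 (E)-3-methylpent-2-en-4-yn-1-ol
Product: 14 (E)-tert-butyldimethyl[(3-methylpent-2-en-4-yn-1-yl)oxy]silane
Conditions: TBSCl, imidazole, CH2Cl2, 0→23 °C
Reagents that add atoms: tert-butyldimethylsilyl chloride CC(C)(C)[Si](C)(C)Cl
Why: Imidazole-promoted silylation of the primary allylic alcohol, with the 9E geometry of the building block unchanged.

Step 9
Reactants: 12 (R)-hydroxy enone; 14 silylated enynol
Product: 16 (1R,4R)-1-[(E)-5-(tert-butyldimethylsilyloxy)-3-methylpent-3-en-1-yn-1-yl]-2,6,6-trimethylcyclohex-2-ene-1,4-diol (3,6-trans), via lithium acetylide 15 (not isolated)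
Conditions: 14 (2.3 equiv), n-BuLi (2.2 equiv), THF, −78 °C; 12, −78→−20 °C; water
Reagents that add atoms: none
Why: 1,2-Addition of a lithium acetylide to a hindered enone (one equivalent is spent on the free hydroxyl): in the favoured envelope the C3 oxygen is pseudo-equatorial, since the other envelope would set it syn-axial to a C1 methyl, and the remaining axial C1 methyl blocks the carbonyl face anti to that oxygen, so axial attack on the face syn to the C3 oxygen sets C6 as (R) and gives the 3,6-trans diol.

Step 10
Reactants: 16 trans enyne diol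
Product: 17 (1S,4R)-4-[(E)-5-(tert-butyldimethylsilyloxy)-3-methylpent-3-en-1-yn-1-yl]-4-hydroxy-3,5,5-trimethylcyclohex-2-en-1-yl benzoate
Conditions: PhCO2H, PPh3, DIAD, toluene, −20→0 °C
Reagents that add atoms: benzoic acid O=C(O)c1ccccc1
Why: Mitsunobu esterification activates only the secondary allylic hydroxyl (the tertiary one is too hindered to form an oxyphosphonium ion) and benzoate displaces it by SN2 with inversion, turning (3R) into (3S) and the trans into the cis 3,6-relationship; SN2' attack at the fully substituted C5 and ionisation are disfavoured by the adjacent electron-withdrawing C6 carbinol carbon.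

Step 11
Reactants: 17 cis benzoate
Product: 18 (1R,4S)-1-[(1E,3E)-5-(tert-butyldimethylsilyloxy)-3-methylpenta-1,3-dien-1-yl]-2,6,6-trimethylcyclohex-2-ene-1,4-diol (3,6-cis)
Conditions: NaAlH2(OCH2CH2OCH3)2, THF, 0→23 °C
Reagents that add atoms: none
Why: Hydroxyl-directed trans-hydroalumination of the propargylic alcohol followed by protonolysis gives the (7E)-alkene, and the same hydride cleaves the benzoate at its carbonyl with retention at C3; the primary silyl ether is inert, silyloxide being too poor a leaving group for vinylogous elimination at this temperature.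

Step 12
Reactants: 18 cis diol
Product: 19 (1R,4S)-4-(tert-butyldimethylsilyloxy)-1-[(1E,3E)-5-(tert-butyldimethylsilyloxy)-3-methylpenta-1,3-dien-1-yl]-2,6,6-trimethylcyclohex-2-en-1-ol
Conditions: TBSCl, imidazole, DMF, 23 °C
Reagents that add atoms: tert-butyldimethylsilyl chloride CC(C)(C)[Si](C)(C)Cl
Why: Silylation is selective for the secondary C3 hydroxyl because the tertiary C6 hydroxyl, flanked by quaternary C1 and by C5, does not react with the silyl chloride under imidazole conditions.

Step 13
Reactants: 19 bis-silyl ether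
Product: 20 (1R,4S)-4-(tert-butyldimethylsilyloxy)-1-[(1E,3E)-5-hydroxy-3-methylpenta-1,3-dien-1-yl]-2,6,6-trimethylcyclohex-2-en-1-ol
Conditions: HF·pyridine, pyridine, THF, 0 °C
Reagents that add atoms: none
Why: Buffered fluoride cleaves the unhindered primary allylic silyl ether much faster than the secondary ring silyl ether, and the excess pyridine keeps the medium from ionising the tertiary bis-allylic alcohol.

Step 14
Reactants: 20 C15 dienol
Product: 22 {(2E,4E)-5-[(1R,4S)-4-(tert-butyldimethylsilyloxy)-1-hydroxy-2,6,6-trimethylcyclohex-2-en-1-yl]-3-methylpenta-2,4-dien-1-yl}triphenylphosphonium bromide, via allylic bromide 21 (not isolated)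
Conditions: CBr4, PPh3, 2,6-lutidine (0.2 equiv), CH2Cl2, −20 °C; then PPh3, 23 °C
Reagents that add atoms: triphenylphosphine c1ccc(cc1)P(c1ccccc1)c1ccccc1; carbon tetrabromide BrC(Br)(Br)Br
Why: Appel bromination converts only the primary allylic alcohol under essentially neutral conditions, and SN2 quaternisation of triphenylphosphine by the dienylic bromide in the same flask avoids both isolation of the labile bromide and the acidic phosphine hydrobromide protocol that would ionise C6–OH.

Step 15
Reactants: 22 C15 phosphonium bromide; 23 (2E,4E,6E)-2,7-dimethylocta-2,4,6-trienedial (C10 dialdehyde)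
Product: 25 all-E C25 aldehyde (3S,6R)-3-(tert-butyldimethylsilyloxy)-6-hydroxy-12'-apo-ε-caroten-12'-al, via phosphorus ylide 24 (not isolated)
Conditions: 23 (2.5 equiv), NaOMe, CH2Cl2/MeOH, 0 °C; then PdCl2(MeCN)2 (cat.), Et3N, CH2Cl2, 23 °C, dark
Reagents that add atoms: none
Why: Wittig olefination of the semi-stabilised dienyl ylide with an excess of the symmetrical dialdehyde stops at mono-olefination and forms C11=C12; the strained (11Z) isomer is equilibrated to all-E by catalytic divalent palladium, and the C6 hydroxyl is left free because hydroxide is too poor a leaving group for vinylogous elimination from the ylide.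

Step 16
Reactants: 25 C25 hydroxy aldehyde
Product: 26 all-E C25 aldehyde with C3–OTBS and C6–OSiMe3
Conditions: N-(trimethylsilyl)imidazole, CH2Cl2, 23 °C, dark
Reagents that add atoms: N-(trimethylsilyl)imidazole C[Si](C)(C)n1ccnc1
Why: The N-silylimidazole is a neutral and powerful silyl donor that caps the hindered tertiary hydroxyl without acid, without enolising the polyenal and without touching the C6 configuration.

Step 17
Reactants: 26 silylated C25 aldehyde
Product: 27 all-E C26 heptaenyl iodide with C3–OTBS and C6–OSiMe3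
Conditions: CHI3, CrCl2, THF, 0 °C, dark
Reagents that add atoms: iodoform IC(I)I
Why: Takai iodo-olefination, in which the gem-dichromium carbenoid from iodoform adds to the aldehyde and elimination gives the (E)-alkenyl iodide (C11'=C12'), a reaction that tolerates silyl ethers and conjugated alpha-branched enals.

**Union and end game**

Step 18
Reactants: 11 ring B buta-1,3-diyne; 28 trimethylaluminium; 27 C26 heptaenyl iodide
Product: 31 tris-silyl ether of the target (3-OTBS 6-OSiMe3 3'-OTBS), via alkenylalane 29 (not isolated), via alkenylzinc chloride 30 (not isolated)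
Conditions: 11 (1.3 equiv), 28, Cp2ZrCl2 (0.3 equiv), CH2Cl2, 0→23 °C; evaporate, THF; ZnCl2, 0 °C; 27, Pd2(dba)3 (2.5 mol%), P(2-furyl)3 (10 mol%), THF/DMF, 0→23 °C, dark
Reagents that add atoms: trimethylaluminium C[Al](C)C (compound 28)
Why: Me3Al and Cp2ZrCl2 form a Zr–Al methylzirconocene species that adds CH3 and metal syn across the terminal C9'≡C10' alkyne, CH3 going to the internal carbon C9' and aluminium ending on C10', which gives the (E)-2-methylalkenylalane 29. ZnCl2 then takes the alkenyl group over to zinc (30), zerovalent palladium inserts into the C11'–I bond of 27, and transmetalation followed by reductive elimination forms C10'–C11' with retention at both alkenyl carbons. The closest known reaction type is the Negishi zirconium-catalysed methylalumination of terminal alkynes, conjugated enynes and silyl-capped butadiynes joined to Pd/Zn-catalysed alkenyl–alkenyl coupling, as used for retinoid and carotenoid chains. No ring closes and no stereocentre is created; the stereochemical outcome is the 9'E geometry (C19' cis and C8' trans to C11'), fixed by the syn addition, and the 11'E geometry, carried over from 27. The step needs site selectivity between the two alkynes and regioselectivity at the terminal one: the internal C7'≡C8' alkyne is shielded by the tetrasubstituted C5'=C6' alkene and the C1' gem-dimethyl group, and a terminal alkyne places methyl on its substituted carbon for steric reasons. All three hydroxyls are silylated so that no O–H destroys the alane, and excess Me3Al is pumped off and replaced by THF before 27 is added, which tempers the aluminium Lewis acids that could ionise the tertiary bis-allylic C6–OSiMe3 group.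

Step 19
Reactants: 31 tris-silyl ether
Product: 32 target, (3S,6R,3'R)-7',8'-didehydro-β,ε-carotene-3,6,3'-triol (CNP0113828.1)
Conditions: Bu4NF, THF, 0→23 °C, dark
Reagents that add atoms: none
Why: Fluoride-induced cleavage of all three Si–O bonds under non-acidic conditions spares the tertiary bis-allylic alcohol and the polyene, and cold, dark handling keeps the 9'E enyne alkene from equilibrating.

**Compound list**
1 | ketoisophorone | CC1=CC(=O)CC(C)(C)C1=O | starting material
2 | (6R)-2,2,6-trimethylcyclohexane-1,4-dione | C[C@@H]1CC(=O)CC(C)(C)C1=O | intermediate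
3 | (4R,6R)-4-hydroxy-2,2,6-trimethylcyclohexan-1-one | C[C@@H]1C[C@@H](O)CC(C)(C)C1=O | intermediate
4 | (4R,6R)-4-(tert-butyldimethylsilyloxy)-2,2,6-trimethylcyclohexan-1-one | C[C@@H]1C[C@@H](O[Si](C)(C)C(C)(C)C)CC(C)(C)C1=O | intermediate
5 | lithium enolate of 4 | [Li]OC1=C(C)C[C@@H](O[Si](C)(C)C(C)(C)C)CC1(C)C | intermediate
6 | (R)-4-(tert-butyldimethylsilyloxy)-2,6,6-trimethylcyclohex-1-en-1-yl trifluoromethanesulfonate | FC(F)(F)S(=O)(=O)OC1=C(C)C[C@@H](O[Si](C)(C)C(C)(C)C)CC1(C)C | intermediate
7 | 1,4-bis(trimethylsilyl)buta-1,3-diyne | C[Si](C)(C)C#CC#C[Si](C)(C)C | starting material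
8 | lithium 4-(trimethylsilyl)buta-1,3-diynide | [Li]C#CC#C[Si](C)(C)C | intermediate
9 | bromo[4-(trimethylsilyl)buta-1,3-diynyl]zinc | Br[Zn]C#CC#C[Si](C)(C)C | intermediate
10 | (R)-silyl-capped ring B diyne | C[Si](C)(C)C#CC#CC1=C(C)C[C@@H](O[Si](C)(C)C(C)(C)C)CC1(C)C | intermediate
11 | (R)-tert-butyl{[4-(buta-1,3-diyn-1-yl)-3,5,5-trimethylcyclohex-3-en-1-yl]oxy}dimethylsilane | C#CC#CC1=C(C)C[C@@H](O[Si](C)(C)C(C)(C)C)CC1(C)C | intermediate
12 | (R)-4-hydroxy-2,6,6-trimethylcyclohex-2-en-1-one | CC1=C[C@H](O)CC(C)(C)C1=O | intermediate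
13 | (E)-3-methylpent-2-en-4-yn-1-ol | C#C/C(C)=C/CO | starting material
14 | (E)-tert-butyldimethyl[(3-methylpent-2-en-4-yn-1-yl)oxy]silane | C#C/C(C)=C/CO[Si](C)(C)C(C)(C)C | intermediate
15 | lithium acetylide of 14 | [Li]C#C/C(C)=C/CO[Si](C)(C)C(C)(C)C | intermediate
16 | (1R,4R)-trans enyne diol | CC1=C[C@H](O)CC(C)(C)[C@]1(O)C#C/C(C)=C/CO[Si](C)(C)C(C)(C)C | intermediate
17 | (1S,4R)-cis enyne benzoate | CC1=C[C@@H](OC(=O)c2ccccc2)CC(C)(C)[C@]1(O)C#C/C(C)=C/CO[Si](C)(C)C(C)(C)C | intermediate
18 | (1R,4S)-cis diene diol, primary OTBS | CC1=C[C@@H](O)CC(C)(C)[C@]1(O)/C=C/C(C)=C/CO[Si](C)(C)C(C)(C)C | intermediate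
19 | (1R,4S)-bis-TBS ether, tertiary OH free | CC1=C[C@@H](O[Si](C)(C)C(C)(C)C)CC(C)(C)[C@]1(O)/C=C/C(C)=C/CO[Si](C)(C)C(C)(C)C | intermediate
20 | (1R,4S)-C15 dienol, C3–OTBS | CC1=C[C@@H](O[Si](C)(C)C(C)(C)C)CC(C)(C)[C@]1(O)/C=C/C(C)=C/CO | intermediate
21 | C15 allylic bromide | CC1=C[C@@H](O[Si](C)(C)C(C)(C)C)CC(C)(C)[C@]1(O)/C=C/C(C)=C/CBr | intermediate
22 | C15 triphenylphosphonium bromide | CC1=C[C@@H](O[Si](C)(C)C(C)(C)C)CC(C)(C)[C@]1(O)/C=C/C(C)=C/C[P+](c1ccccc1)(c1ccccc1)c1ccccc1.[Br-] | intermediate
23 | (2E,4E,6E)-2,7-dimethylocta-2,4,6-trienedial | O=C/C(C)=C/C=C/C=C(C)/C=O | starting material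
24 | C15 phosphorus ylide | CC1=C[C@@H](O[Si](C)(C)C(C)(C)C)CC(C)(C)[C@]1(O)/C=C/C(C)=C/C=P(c1ccccc1)(c1ccccc1)c1ccccc1 | intermediate
25 | all-E C25 aldehyde, C6–OH free | CC1=C[C@@H](O[Si](C)(C)C(C)(C)C)CC(C)(C)[C@]1(O)/C=C/C(C)=C/C=C/C(C)=C/C=C/C=C(C)/C=O | intermediate
26 | all-E C25 aldehyde, C6–OSiMe3 | CC1=C[C@@H](O[Si](C)(C)C(C)(C)C)CC(C)(C)[C@]1(O[Si](C)(C)C)/C=C/C(C)=C/C=C/C(C)=C/C=C/C=C(C)/C=O | intermediate
27 | all-E C26 heptaenyl iodide | CC1=C[C@@H](O[Si](C)(C)C(C)(C)C)CC(C)(C)[C@]1(O[Si](C)(C)C)/C=C/C(C)=C/C=C/C(C)=C/C=C/C=C(C)/C=C/I | intermediate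
28 | trimethylaluminium | C[Al](C)C | starting material
29 | (E)-alkenyl(dimethyl)alane of ring B | C[Al](C)/C=C(\C)C#CC1=C(C)C[C@@H](O[Si](C)(C)C(C)(C)C)CC1(C)C | intermediate
30 | (E)-alkenylzinc chloride of ring B | Cl[Zn]/C=C(\C)C#CC1=C(C)C[C@@H](O[Si](C)(C)C(C)(C)C)CC1(C)C | intermediate
31 | tris-silyl ether of the target | CC1=C[C@@H](O[Si](C)(C)C(C)(C)C)CC(C)(C)[C@]1(O[Si](C)(C)C)/C=C/C(C)=C/C=C/C(C)=C/C=C/C=C(C)/C=C/C=C(\C)C#CC1=C(C)C[C@@H](O[Si](C)(C)C(C)(C)C)CC1(C)C | intermediate
32 | (3S,6R,3'R)-7',8'-didehydro-β,ε-carotene-3,6,3'-triol | CC1=C[C@@H](O)CC(C)(C)[C@]1(O)/C=C/C(C)=C/C=C/C(C)=C/C=C/C=C(C)/C=C/C=C(\C)C#CC1=C(C)C[C@@H](O)CC1(C)C | target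

**Step count**
- Total step count: 19.
- Longest linear sequence: 12 steps. These are steps 7 and 9–19 from 1, or equally steps 8 and 9–19 from 13.

**Steps most likely to fail**

1. Step 18.
   - What may go wrong:
     - Me3Al may metalate the acidic diynyl C–H instead of carbometalating the alkyne.
     - Conjugation may erode the regiocontrol of methyl delivery.
     - Methyl may be transferred to the iodide.
     - Residual aluminium chlorides may ionise the C6 silyl ether.
     - The heptaenyl iodide may decay during a slow coupling.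
   - Fallback: it sets out from 11 and 26 and comes back at 31. It keeps aluminium away from the ring A half and reverses the coupling polarity.
     - Diyne 11 is methylaluminated as before to alane 29 and quenched with I2 at −30 °C, giving the (E)-iodoenyne F1.
     - Aldehyde 26 is homologated with Cl2CHBpin, CrCl2 and LiI in THF (Takai–Utimoto boryl-olefination) to the all-E heptaenyl pinacol boronate F2.
     - Suzuki–Miyaura coupling of the two (Pd(PPh3)4, aqueous K3PO4, THF, 23 °C, dark) forms the same C10'–C11' bond and gives 31.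

2. Step 10.
   - What may go wrong:
     - The activated allylic oxyphosphonium ion may ionise, with loss of stereochemical integrity at C3.
     - Allylic transposition or elimination to a ring diene may compete.
     - The C6 hydroxyl may capture C3 from the opposite face and form a 3,6-oxygen bridge.
   - Fallback: it sets out from 16 and comes back at 18. It replaces substitution by oxidation and reagent-controlled reduction.
     - MnO2 in CH2Cl2 oxidises only the secondary allylic alcohol, giving the (R)-hydroxy enynyl enone F3.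
     - Asymmetric transfer hydrogenation with RuCl[(S,S)-TsDPEN](p-cymene) in iPrOH acts on the same type of carbonyl as step 7. With the mirror-image ligand it should give the (1R,4S)-cis enyne diol F4.
     - F4 is reduced with NaAlH2(OCH2CH2OCH3)2 as in step 11 to give 18.

3. Step 17.
   - What may go wrong:
     - The trimethylsilyl ether may be lost to the trivalent chromium salts.
     - The E geometry may erode at the new or at older double bonds.
     - The long polyenyl iodide may decompose during work-up and chromatography.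
   - Fallback: it sets out from 23 and 22 and comes back at 27. It moves the iodo-olefination to the small symmetrical fragment.
     - An excess of dialdehyde 23 is treated with CHI3 and CrCl2, giving the mono-olefinated (2E,4E,6E,8E)-9-iodo-2,7-dimethylnona-2,4,6,8-tetraenal F5.
     - Ylide 24, made from 22 with NaOMe, is condensed with F5 to give the all-E C26 iodide with free C6 hydroxyl F6.
     - N-(Trimethylsilyl)imidazole, used as in step 16, then gives 27.

**Further compounds**
F1 | step 18 | (R)-tert-butyl{[4-((E)-4-iodo-3-methylbut-3-en-1-yn-1-yl)-3,5,5-trimethylcyclohex-3-en-1-yl]oxy}dimethylsilane | I/C=C(\C)C#CC1=C(C)C[C@@H](O[Si](C)(C)C(C)(C)C)CC1(C)C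
F2 | step 18 | all-E heptaenyl pinacol boronate of the silylated ring A half | CC1=C[C@@H](O[Si](C)(C)C(C)(C)C)CC(C)(C)[C@]1(O[Si](C)(C)C)/C=C/C(C)=C/C=C/C(C)=C/C=C/C=C(C)/C=C/B1OC(C)(C)C(C)(C)O1
F3 | step 10 | (R)-4-[(E)-5-(tert-butyldimethylsilyloxy)-3-methylpent-3-en-1-yn-1-yl]-4-hydroxy-3,5,5-trimethylcyclohex-2-en-1-one | CC1=CC(=O)CC(C)(C)[C@]1(O)C#C/C(C)=C/CO[Si](C)(C)C(C)(C)C
F4 | step 10 | (1R,4S)-1-[(E)-5-(tert-butyldimethylsilyloxy)-3-methylpent-3-en-1-yn-1-yl]-2,6,6-trimethylcyclohex-2-ene-1,4-diol | CC1=C[C@@H](O)CC(C)(C)[C@]1(O)C#C/C(C)=C/CO[Si](C)(C)C(C)(C)C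
F5 | step 17 | (2E,4E,6E,8E)-9-iodo-2,7-dimethylnona-2,4,6,8-tetraenal | O=C/C(C)=C/C=C/C=C(C)/C=C/I
F6 | step 17 | all-E C26 heptaenyl iodide with C3–OTBS and free C6–OH | CC1=C[C@@H](O[Si](C)(C)C(C)(C)C)CC(C)(C)[C@]1(O)/C=C/C(C)=C/C=C/C(C)=C/C=C/C=C(C)/C=C/I
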